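The cyclohexanone ring is numbered C1 (C=O), C2 (C–Me), C3, C4 (CH2), C5 (CH–isopropenyl), C6 (CH–O). Read this way, the ring is two isomeric C5 enals: C1–C4 is tiglaldehyde, C5–C6 plus the isopropenyl group is prenal, and the vicinal oxygens on C1 and C6 are their aldehyde oxygens. Both enals are bound as dienol ethers to one silicon atom. Heating this bis(dienyloxy)silane brings about an intramolecular Diels–Alder reaction that forms C4–C5 and C1–C6 in one operation. The temporary O–Si–O tether enforces the head-to-head regiochemistry and the E enol ether sets C5/C6 trans. Desilylation, allylic oxidation, lipase resolution, epoxidation and esterification follow.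

Key step: step 2

Remark: the ring carbons keep the numbers C1–C6 of the first paragraph throughout. Compounds 6, 7 and 8 are racemic and are drawn as the enantiomer that leads to the target (descriptors with an asterisk are relative). Compounds 6 and 7 are expected mainly as the isomer with the C1 oxygen cis to the C6 oxygen; the C1 epimer is carried along, because C1 becomes the carbonyl carbon in step 4.

Step 1
Reactants: 1 3-methylbut-2-enal (prenal); 2 di(propan-2-yl)silanediyl bis(trifluoromethanesulfonate); 3 (2E)-2-methylbut-2-enal (tiglaldehyde)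
Product: 5 {[(1E)-2-methylbuta-1,3-dien-1-yl]oxy}{[(1E)-3-methylbuta-1,3-dien-1-yl]oxy}di(propan-2-yl)silane, via dienyloxysilyl triflate 4 (not isolated)
Conditions: 2 (1.0 equiv), CH2Cl2, −78 °C; 1 (1.0 equiv), Et3N (1.2 equiv), −78 → −30 °C; then 3 (1.1 equiv), Et3N (1.5 equiv), −30 °C → rt
Reagents that add atoms: none
Why: Soft enolization (O-silylation of each enal, then γ-deprotonation by Et3N) gives the dienol silyl ethers; the first Si–OTf bond of 2 should react much faster than the second, so the two enals can be put on silicon one after the other, and deprotonation through the s-trans silyloxocarbenium ion places oxygen trans to the vinyl carbon (1E in both dienyl groups).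

Step 2
Reactants: 5 {[(1E)-2-methylbuta-1,3-dien-1-yl]oxy}{[(1E)-3-methylbuta-1,3-dien-1-yl]oxy}di(propan-2-yl)silane
Product: 6 rac-(3aR*,4R*,7aS*)-7-methyl-2,2-di(propan-2-yl)-4-(prop-1-en-2-yl)-3a,4,5,7a-tetrahydro-1,3,2-benzodioxasilole
Conditions: toluene (0.01 M), BHT (cat.), N,O-bis(trimethylsilyl)acetamide (cat.), 150 °C, sealed tube
Reagents that add atoms: none
Why: Concerted thermal [4+2] cycloaddition (intramolecular Diels–Alder reaction) in which the s-cis 1-silyloxy-2-methylbutadiene unit (C1–C4, oxygen outside) is the 4π partner and the enol ether double bond C5=C6 of the second dienyl group is the 2π partner. The closest known reaction types are the silaketal-tethered (temporary silicon connection) Diels–Alder reaction and the thermal [4+2] cyclization of 1,3,8-nonatriene-type bis-dienes. The cyclohexene ring closes by suprafacial addition across the diene termini C1 and C4, and the five-membered 1,3,2-dioxasilolane closes in the fused mode because its three-atom O–Si–O chain links the two termini that bond to each other. Regiochemistry, the selectivity that matters most, is secured by that tether alone: C1 can only reach C6, so C4 must bond to C5, an orientation for which two electron-rich, untethered partners would show neither reactivity nor bias. Of the new stereocenters, C5 and C6 are set trans by the E geometry of the enol ether (stereospecific), while C1 follows from the cis ring fusion preferred by the small ring and is lost in step 4. Periselectivity is secured because the alternative role of the two dienes would create a quaternary carbon, high dilution holds back intermolecular dimerization, and no element controls the absolute configuration, so 6 is racemic.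

Step 3
Reactants: 6 rac-(3aR*,4R*,7aS*)-7-methyl-2,2-di(propan-2-yl)-4-(prop-1-en-2-yl)-3a,4,5,7a-tetrahydro-1,3,2-benzodioxasilole (crude)
Product: 7 rac-(1R*,2S*,6R*)-3-methyl-6-(prop-1-en-2-yl)cyclohex-3-ene-1,2-diol
Conditions: HF·pyridine, pyridine, THF, 0 °C
Reagents that add atoms: none
Why: Fluoride-mediated silyl ether cleavage opens both Si–O bonds of the strained dialkoxysilane under buffered conditions that should leave the allylic diol and both alkenes untouched; no stereocenter changes.

Step 4
Reactants: 7 rac-(1R*,2S*,6R*)-3-methyl-6-(prop-1-en-2-yl)cyclohex-3-ene-1,2-diol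
Product: 8 rac-(5R*,6R*)-6-hydroxy-2-methyl-5-(prop-1-en-2-yl)cyclohex-2-en-1-one
Conditions: activated MnO2 (15 equiv), CH2Cl2, rt, stopped when 7 is consumed
Reagents that add atoms: none
Why: Chemoselective allylic oxidation by activated MnO2 should convert only the allylic C1 carbinol, so both C1 epimers converge on one conjugated enone while the C6 carbinol and the trans C5/C6 relationship stay intact.

Step 5
Reactants: 8 rac-(5R*,6R*)-6-hydroxy-2-methyl-5-(prop-1-en-2-yl)cyclohex-2-en-1-one
Product: 9 (5R,6R)-6-hydroxy-2-methyl-5-(prop-1-en-2-yl)cyclohex-2-en-1-one (recovered unreacted alcohol)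
Conditions: Burkholderia cepacia lipase (Amano PS, immobilized), vinyl acetate (3 equiv), t-BuOMe, 30 °C, run to about 55% conversion; chromatography
Reagents that add atoms: none
Why: Lipase-catalyzed kinetic resolution by enantioselective transesterification: by the Kazlauskas rule (C5 side as the large, C1 carbonyl side as the medium substituent) the (6S) enantiomer should be acetylated faster, so (5R,6R)-9 should be recovered in high enantiomeric purity once conversion passes one half; its configuration is to be confirmed (Mosher ester) before it is used.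

Step 6
Reactants: 9 (5R,6R)-6-hydroxy-2-methyl-5-(prop-1-en-2-yl)cyclohex-2-en-1-one
Product: 10 (1S,3R,4R,6S)-3-hydroxy-1-methyl-4-(prop-1-en-2-yl)-7-oxabicyclo[4.1.0]heptan-2-one
Conditions: 30% H2O2, NaOH (aq., 0.2 equiv), MeOH, 0 °C, short reaction time
Reagents that add atoms: hydrogen peroxide, OO
Why: Weitz–Scheffer nucleophilic epoxidation: hydroperoxide should add to C3 of the enone anti to the C5 isopropenyl group, as in carvone, and the enolate closes at C2 on the same face, which sets C2 and C3 with the epoxide trans to isopropenyl and cis to the C6 hydroxyl; the isolated isopropenyl alkene does not react.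

Step 7
Reactants: 11 3-methylbut-2-en-1-ol (prenol); 12 (2E)-2-methylbut-2-enoyl chloride (tigloyl chloride)
Product: 13 3-methylbut-2-en-1-yl (2E)-2-methylbut-2-enoate (prenyl tiglate)
Conditions: Et3N, DMAP (cat.), CH2Cl2, 0 °C → rt
Reagents that add atoms: none
Why: DMAP-catalyzed acylation of the primary allylic alcohol by the acid chloride; no stereocenter is formed and the E geometry of the tigloyl group is not touched.

Step 8
Reactants: 13 3-methylbut-2-en-1-yl (2E)-2-methylbut-2-enoate
Product: 14 (2E)-3-methyl-4-oxobut-2-en-1-yl (2E)-2-methylbut-2-enoate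
Conditions: SeO2 (1.2 equiv), 1,4-dioxane (2% H2O), 80 °C
Reagents that add atoms: selenium dioxide, O=[Se]=O
Why: Riley allylic oxidation (ene reaction, then [2,3]-sigmatropic shift) should take place at the E methyl group of the electron-rich trisubstituted alkene and leave the electron-poor tigloyl alkene alone, which gives the E enal.

Step 9
Reactants: 14 (2E)-3-methyl-4-oxobut-2-en-1-yl (2E)-2-methylbut-2-enoate
Product: 15 (2E)-2-methyl-4-{[(2E)-2-methylbut-2-enoyl]oxy}but-2-enoic acid
Conditions: NaClO2, NaH2PO4, 2-methylbut-2-ene, t-BuOH/H2O, 0 °C → rt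
Reagents that add atoms: sodium chlorite, [Na+].[O-]Cl=O
Why: Pinnick (Lindgren) oxidation converts the enal into the acid without touching either alkene or the ester, with 2-methylbut-2-ene trapping the hypochlorite.

Step 10
Reactants: 10 (1S,3R,4R,6S)-3-hydroxy-1-methyl-4-(prop-1-en-2-yl)-7-oxabicyclo[4.1.0]heptan-2-one; 15 (2E)-2-methyl-4-{[(2E)-2-methylbut-2-enoyl]oxy}but-2-enoic acid
Product: 16 (1S,3R,4R,6S)-1-methyl-2-oxo-4-(prop-1-en-2-yl)-7-oxabicyclo[4.1.0]heptan-3-yl (2E)-2-methyl-4-{[(2E)-2-methylbut-2-enoyl]oxy}but-2-enoate (CNP0251261.1)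
Conditions: DCC, DMAP (cat.), CH2Cl2, 0 °C → rt
Reagents that add atoms: none
Why: Steglich esterification of the secondary ketol hydroxyl under neutral conditions; the α-carbon of the acid bears no hydrogen, so its alkene geometry should hold, and C6 keeps its trans (thermodynamically preferred) configuration.

Compound list
1 | 3-methylbut-2-enal (prenal) | CC(C)=CC=O | starting material
2 | di(propan-2-yl)silanediyl bis(trifluoromethanesulfonate) | CC(C)[Si](C(C)C)(OS(=O)(=O)C(F)(F)F)OS(=O)(=O)C(F)(F)F | starting material
3 | (2E)-2-methylbut-2-enal (tiglaldehyde) | C/C=C(\C)C=O | starting material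
4 | {[(1E)-3-methylbuta-1,3-dien-1-yl]oxy}di(propan-2-yl)silyl trifluoromethanesulfonate | CC(C)[Si](C(C)C)(O/C=C/C(C)=C)OS(=O)(=O)C(F)(F)F | intermediate
5 | {[(1E)-2-methylbuta-1,3-dien-1-yl]oxy}{[(1E)-3-methylbuta-1,3-dien-1-yl]oxy}di(propan-2-yl)silane | CC(C)[Si](C(C)C)(O/C=C/C(C)=C)O/C=C(\C)C=C | intermediate
6 | rac-(3aR*,4R*,7aS*)-7-methyl-2,2-di(propan-2-yl)-4-(prop-1-en-2-yl)-3a,4,5,7a-tetrahydro-1,3,2-benzodioxasilole (racemic; isopropenyl trans to the oxygen on C3a, cis ring fusion) | C=C(C)[C@H]1CC=C(C)[C@@H]2O[Si](C(C)C)(C(C)C)O[C@H]12 | intermediate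
7 | rac-(1R*,2S*,6R*)-3-methyl-6-(prop-1-en-2-yl)cyclohex-3-ene-1,2-diol (racemic) | C=C(C)[C@H]1CC=C(C)[C@H](O)[C@@H]1O | intermediate
8 | rac-(5R*,6R*)-6-hydroxy-2-methyl-5-(prop-1-en-2-yl)cyclohex-2-en-1-one (racemic, trans) | C=C(C)[C@H]1CC=C(C)C(=O)[C@@H]1O | intermediate
9 | (5R,6R)-6-hydroxy-2-methyl-5-(prop-1-en-2-yl)cyclohex-2-en-1-one (single enantiomer) | C=C(C)[C@H]1CC=C(C)C(=O)[C@@H]1O | intermediate
10 | (1S,3R,4R,6S)-3-hydroxy-1-methyl-4-(prop-1-en-2-yl)-7-oxabicyclo[4.1.0]heptan-2-one | C=C(C)[C@H]1C[C@@H]2O[C@]2(C)C(=O)[C@@H]1O | intermediate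
11 | 3-methylbut-2-en-1-ol (prenol) | CC(C)=CCO | starting material
12 | (2E)-2-methylbut-2-enoyl chloride (tigloyl chloride) | C/C=C(\C)C(Cl)=O | starting material
13 | 3-methylbut-2-en-1-yl (2E)-2-methylbut-2-enoate | C/C=C(\C)C(=O)OCC=C(C)C | intermediate
14 | (2E)-3-methyl-4-oxobut-2-en-1-yl (2E)-2-methylbut-2-enoate | C/C=C(\C)C(=O)OC/C=C(\C)C=O | intermediate
15 | (2E)-2-methyl-4-{[(2E)-2-methylbut-2-enoyl]oxy}but-2-enoic acid | C/C=C(\C)C(=O)OC/C=C(\C)C(=O)O | intermediate
16 | (1S,3R,4R,6S)-1-methyl-2-oxo-4-(prop-1-en-2-yl)-7-oxabicyclo[4.1.0]heptan-3-yl (2E)-2-methyl-4-{[(2E)-2-methylbut-2-enoyl]oxy}but-2-enoate | C=C(C)[C@H]1C[C@@H]2O[C@]2(C)C(=O)[C@@H]1OC(=O)/C(C)=C/COC(=O)/C(C)=C/C | target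

Total step count: 10. Longest linear sequence: 7 steps (steps 1 to 6 and step 10); steps 7 to 9 make the side-chain acid in a parallel branch.

Steps most likely to fail

Step 2. The cycloaddition may lose periselectivity, with the prenal-derived diene reacting as the 4π partner and the trisubstituted enol ether of the other group as the 2π partner. The silyl dienol ethers may also undergo thermal silyl shifts or decomposition before the slow, unactivated ring closure takes place. The fallback removes the diene character of the 2π partner and makes the pair one of normal electron demand. It sets out from 2 and 3: soft enolization of 3 on 2, as in step 1, gives {[(1E)-2-methylbuta-1,3-dien-1-yl]oxy}di(propan-2-yl)silyl trifluoromethanesulfonate F1. Treating it in the same flask with sodium 3-oxobut-1-en-1-olate (from acetone, ethyl formate and NaOMe) gives (3E)-4-[({[(1E)-2-methylbuta-1,3-dien-1-yl]oxy}di(propan-2-yl)silyl)oxy]but-3-en-2-one F2. Heating F2 in toluene should give, again under control of the O–Si–O tether, rac-1-[(3aR*,4S*,7aS*)-7-methyl-2,2-di(propan-2-yl)-3a,4,5,7a-tetrahydro-1,3,2-benzodioxasilol-4-yl]ethan-1-one F3. Wittig methylenation of the acetyl group (Ph3P=CH2, THF, 0 °C) comes back to the route at 6.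

Step 5. The lipase may discriminate poorly between the enantiomers of this ketol, or acylate in the opposite sense, so that the recovered alcohol is the wrong or an impure enantiomer. The fallback replaces the enzymatic resolution by a physical one. It sets out from 8, whose enantiomers are separated by preparative chromatography on a chiral stationary phase (amylose tris(3,5-dimethylphenylcarbamate)). This makes no new compound (F0) and comes back to the route at 9.

Step 6. Under alkaline hydroperoxide the free ketol may epimerize at C6 through the enediol, transpose its carbonyl and hydroxyl groups, or be cleaved oxidatively between C1 and C6. The fallback masks the hydroxyl group during the epoxidation. It sets out from 9, which is silylated (Et3SiCl, imidazole, CH2Cl2) to (5R,6R)-2-methyl-5-(prop-1-en-2-yl)-6-[(triethylsilyl)oxy]cyclohex-2-en-1-one F4. Epoxidation as in step 6 should give (1S,3R,4R,6S)-1-methyl-4-(prop-1-en-2-yl)-3-[(triethylsilyl)oxy]-7-oxabicyclo[4.1.0]heptan-2-one F5, and HF·pyridine in THF comes back to the route at 10.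

Further compounds
F1 | step 2 | {[(1E)-2-methylbuta-1,3-dien-1-yl]oxy}di(propan-2-yl)silyl trifluoromethanesulfonate | CC(C)[Si](C(C)C)(O/C=C(\C)C=C)OS(=O)(=O)C(F)(F)F
F2 | step 2 | (3E)-4-[({[(1E)-2-methylbuta-1,3-dien-1-yl]oxy}di(propan-2-yl)silyl)oxy]but-3-en-2-one | CC(=O)/C=C/O[Si](C(C)C)(C(C)C)O/C=C(\C)C=C
F3 | step 2 | rac-1-[(3aR*,4S*,7aS*)-7-methyl-2,2-di(propan-2-yl)-3a,4,5,7a-tetrahydro-1,3,2-benzodioxasilol-4-yl]ethan-1-one | CC(=O)[C@H]1CC=C(C)[C@@H]2O[Si](C(C)C)(C(C)C)O[C@H]12
F0 | step 5 | none | none
F4 | step 6 | (5R,6R)-2-methyl-5-(prop-1-en-2-yl)-6-[(triethylsilyl)oxy]cyclohex-2-en-1-one | C=C(C)[C@H]1CC=C(C)C(=O)[C@@H]1O[Si](CC)(CC)CC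
F5 | step 6 | (1S,3R,4R,6S)-1-methyl-4-(prop-1-en-2-yl)-3-[(triethylsilyl)oxy]-7-oxabicyclo[4.1.0]heptan-2-one | C=C(C)[C@H]1C[C@@H]2O[C@]2(C)C(=O)[C@@H]1O[Si](CC)(CC)CC
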